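**Strategy.** Lignan numbering is used. Ring A (C7'–O–C9–C8–C8') is disconnected into formaldehyde (the O–C9 unit) and a C8/C8'/C7' 1,3-zwitterion, masked as a cis-2-aryl-3-(silyloxymethyl)cyclopropane-1,1-diester. The design exploits the 1,3-relationship between the benzylic ether carbon C7' (cation-stabilising aryl) and the quaternary carbinol carbon C8 (malonate level). A Lewis acid-catalysed (3+2) cycloaddition forms the O–C7' and C9–C8 bonds in one operation, with inversion at C7' giving the exo aryl group. Afterwards one ester lactonises to ring B, the other is exchanged for the C8 hydroxyl, and the second syringyl unit is added to the lactone carbonyl (C7).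

Key step: step 5

Remark: C7/C7' are the benzylic carbons, C8/C8' the ring-fusion carbons and C9/C9' the OCH2 carbons; in step 4 the ligand antipode that delivers (2R,3R)-7 is chosen; 8 is handled as its polymer paraformaldehyde.

**Step 1**
Reactants: 1 4-bromo-2,6-dimethoxyphenol
Product: 2 2-(benzyloxy)-5-bromo-1,3-dimethoxybenzene
Conditions: BnBr (1.1 equiv), K2CO3 (1.5 equiv), DMF, 60 °C
Reagents that add atoms: benzyl bromide, BrCc1ccccc1
Why: Williamson O-alkylation of the phenoxide (SN2 at the benzylic carbon) should be clean because both ortho positions are blocked by methoxy groups.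

**Step 2**
Reactants: 2 2-(benzyloxy)-5-bromo-1,3-dimethoxybenzene; 3 tert-butyl(diphenyl)(prop-2-yn-1-yloxy)silane
Product: 4 {[3-(4-benzyloxy-3,5-dimethoxyphenyl)prop-2-yn-1-yl]oxy}(tert-butyl)diphenylsilane
Conditions: PdCl2(PPh3)2 (3 mol%), CuI (5 mol%), Et3N, DMF, 80 °C
Reagents that add atoms: none
Why: Sonogashira coupling of the aryl bromide with the terminal alkyne installs C7', C8' and C9' with the C9' oxygen already silylated, and neither the aryl benzyl ether nor the silyl ether reacts.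

**Step 3**
Reactants: 4 {[3-(4-benzyloxy-3,5-dimethoxyphenyl)prop-2-yn-1-yl]oxy}(tert-butyl)diphenylsilane
Product: 5 (Z)-{[3-(4-benzyloxy-3,5-dimethoxyphenyl)prop-2-en-1-yl]oxy}(tert-butyl)diphenylsilane
Conditions: H2 (1 atm), Pd/CaCO3 poisoned with Pb(OAc)2, quinoline, EtOAc, rt
Reagents that add atoms: none
Why: Lindlar semi-hydrogenation adds hydrogen syn and stops at the (Z)-alkene, which fixes the cis relationship needed in the cyclopropane while the poisoned catalyst spares the aryl benzyl ether.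

**Step 4**
Reactants: 5 (Z)-{[3-(4-benzyloxy-3,5-dimethoxyphenyl)prop-2-en-1-yl]oxy}(tert-butyl)diphenylsilane; 6 dimethyl 2-(phenyl-λ3-iodanylidene)malonate
Product: 7 dimethyl (2R,3R)-2-(4-benzyloxy-3,5-dimethoxyphenyl)-3-[(tert-butyldiphenylsilyloxy)methyl]cyclopropane-1,1-dicarboxylate (aryl and silyloxymethyl groups cis)
Conditions: 6 (1.5 equiv), Cu(MeCN)4PF6 (10 mol%), chiral side-arm-modified bis(oxazoline) ligand (SaBOX type, 12 mol%), 4 Å MS, toluene, 0 °C → rt
Reagents that add atoms: none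
Why: Asymmetric cyclopropanation by a copper malonate carbene generated from the iodonium ylide is concerted and stereospecific, so the (Z)-alkene should give the cis-cyclopropane while the chiral ligand selects the alkene face and thereby sets C7' and C8'.

**Step 5**
Reactants: 7 dimethyl (2R,3R)-2-(4-benzyloxy-3,5-dimethoxyphenyl)-3-[(tert-butyldiphenylsilyloxy)methyl]cyclopropane-1,1-dicarboxylate; 8 formaldehyde (as paraformaldehyde)
Product: 9 dimethyl (4R,5S)-5-(4-benzyloxy-3,5-dimethoxyphenyl)-4-[(tert-butyldiphenylsilyloxy)methyl]oxolane-3,3-dicarboxylate (4,5-trans)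
Conditions: paraformaldehyde (5 equiv of CH2O), Sn(OTf)2 (10 mol%), 4 Å MS, ClCH2CH2Cl, 0 °C → rt
Reagents that add atoms: none
Why: The Lewis acid chelates the geminal diester and polarises the C8–C7' bond, the oxygen of formaldehyde attacks the benzylic carbon C7' from the rear (SN2-like, inversion) while the malonate departs as its tin enolate, and the enolate carbon C8 then closes onto the new oxocarbenium carbon C9, so that the O–C7' and C9–C8 bonds form in one operation. The closest known reaction type is the Lewis acid-catalysed (3+2) cycloaddition of 2-arylcyclopropane-1,1-dicarboxylates with aldehydes to tetrahydrofurans, here with the simplest aldehyde and a 2,3-disubstituted cyclopropane. Ring A is closed by an intermolecular substitution followed by a 5-endo-trig aldol-type attack of the enolate on the oxocarbenium ion, a mode that is open to such cationic electrophiles. C7' is the only stereocentre made: inversion of the (2R) carbon of the cis-cyclopropane places the aryl group trans to the silyloxymethyl arm (5S), C8' is carried through untouched and C8 is not yet stereogenic. The step needs cleavage of the C8–C7' bond and not of the C8–C8' bond, which the cation-stabilising aryl group secures, and it needs the 4,5-trans product, which is favoured both by the stereospecific course and, should ionisation intervene, by kinetic and thermodynamic preference in the monocyclic tetrahydrofuran.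

**Step 6**
Reactants: 9 dimethyl (4R,5S)-5-(4-benzyloxy-3,5-dimethoxyphenyl)-4-[(tert-butyldiphenylsilyloxy)methyl]oxolane-3,3-dicarboxylate
Product: 11 methyl (3aR,4S,6aR)-4-(4-benzyloxy-3,5-dimethoxyphenyl)-1-oxotetrahydro-1H,3H-furo[3,4-c]furan-6a-carboxylate (cis-fused; aryl exo), via hydroxy diester 10 (not isolated)
Conditions: TBAF (1.2 equiv), THF, 0 °C → rt; aq. NH4Cl
Reagents that add atoms: none
Why: Fluoride cleaves the silyl ether and the freed alkoxide attacks the only ester cis to it (5-exo-trig lactonisation), which closes ring B as a lactone, tells the two esters apart and leaves the surviving ester on the convex face at C8.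

**Step 7**
Reactants: 11 methyl (3aR,4S,6aR)-4-(4-benzyloxy-3,5-dimethoxyphenyl)-1-oxotetrahydro-1H,3H-furo[3,4-c]furan-6a-carboxylate
Product: 12 (3aR,4S,6aR)-4-(4-benzyloxy-3,5-dimethoxyphenyl)tetrahydro-1H,3H-furo[3,4-c]furan-1-one (cis-fused; aryl exo)
Conditions: LiCl (3 equiv), H2O (2 equiv), DMSO, 140 °C
Reagents that add atoms: none
Why: Krapcho dealkoxycarbonylation (SN2 demethylation by chloride, decarboxylation, protonation of the lactone enolate) removes the bridgehead ester, and protonation can only give the cis-fused bicycle.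

**Step 8**
Reactants: 12 (3aR,4S,6aR)-4-(4-benzyloxy-3,5-dimethoxyphenyl)tetrahydro-1H,3H-furo[3,4-c]furan-1-one
Product: 14 (3aR,4S,6aS)-4-(4-benzyloxy-3,5-dimethoxyphenyl)-6a-hydroxytetrahydro-1H,3H-furo[3,4-c]furan-1-one, via potassium enolate 13 (not isolated)
Conditions: KHMDS (1.2 equiv), THF, −78 °C; 2-(phenylsulfonyl)-3-phenyloxaziridine (1.5 equiv), −78 °C; aq. NH4Cl
Reagents that add atoms: 2-(phenylsulfonyl)-3-phenyloxaziridine, O=S(=O)(c1ccccc1)N1OC1c1ccccc1
Why: Davis oxidation of the lactone enolate can deliver oxygen to C8 only from the convex face of the cis-fused bicycle, which sets the C8 hydroxyl cis to H8' (8S), while β-elimination of the ring A oxygen is disfavoured because the C9–O bond lies in the enolate plane.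

**Step 9**
Reactants: 14 (3aR,4S,6aS)-4-(4-benzyloxy-3,5-dimethoxyphenyl)-6a-hydroxytetrahydro-1H,3H-furo[3,4-c]furan-1-one; 2 2-(benzyloxy)-5-bromo-1,3-dimethoxybenzene
Product: 16 (3aR,4S,6aS)-1,4-bis(4-benzyloxy-3,5-dimethoxyphenyl)tetrahydro-1H,3H-furo[3,4-c]furan-1,6a-diol (lactol; both anomers at C1), via aryllithium 15 (not isolated)
Conditions: 2 (2.6 equiv), n-BuLi (2.5 equiv), THF, −78 °C; then 14, −78 → −40 °C; aq. NH4Cl
Reagents that add atoms: none
Why: Bromine–lithium exchange gives the aryllithium, of which one equivalent deprotonates the tertiary alcohol and another adds to the lactone carbonyl (C7), the lithium hemiketal being stable at low temperature so that addition should stop at the lactol.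

**Step 10**
Reactants: 16 (3aR,4S,6aS)-1,4-bis(4-benzyloxy-3,5-dimethoxyphenyl)tetrahydro-1H,3H-furo[3,4-c]furan-1,6a-diol
Product: 18 (3R,3aS,6S,6aR)-3,6-bis(4-benzyloxy-3,5-dimethoxyphenyl)tetrahydro-1H,3H-furo[3,4-c]furan-3a-ol (4,4'-di-O-benzyl-8-hydroxysyringaresinol), via triol 17 (not isolated)
Conditions: NaBH4 (3 equiv), THF/MeOH, 0 °C → rt; then HCl in MeOH to pH 1, 0 °C → rt
Reagents that add atoms: none
Why: Borohydride reduces the hydroxy ketone tautomer of the lactol to the triol, and acid then ionises the benzylic carbinol so that the C9' hydroxyl captures the cation (SN1, 5-exo-trig cycloetherification) with the aryl group on the convex face, both carbinol epimers converging on the (7R) exo isomer.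

**Step 11**
Reactants: 18 (3R,3aS,6S,6aR)-3,6-bis(4-benzyloxy-3,5-dimethoxyphenyl)tetrahydro-1H,3H-furo[3,4-c]furan-3a-ol
Product: 19 (3R,3aS,6S,6aR)-3,6-bis(4-hydroxy-3,5-dimethoxyphenyl)tetrahydro-1H,3H-furo[3,4-c]furan-3a-ol, (7R,8S,7'S,8'R)-8-hydroxysyringaresinol
Conditions: H2 (1 atm), Pd/C (10 wt% Pd), EtOAc/EtOH, rt, stopped after uptake of 2 equiv
Reagents that add atoms: none
Why: Hydrogenolysis of the two aryl benzyl ethers is much faster than cleavage of the dialkyl benzylic C–O bonds of the furofuran, so both phenols should be freed without touching a stereocentre.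

**Compound list**
1 | 4-bromo-2,6-dimethoxyphenol | COc1cc(Br)cc(OC)c1O | starting material
2 | 2-(benzyloxy)-5-bromo-1,3-dimethoxybenzene | COc1cc(Br)cc(OC)c1OCc1ccccc1 | intermediate
3 | tert-butyl(diphenyl)(prop-2-yn-1-yloxy)silane | C#CCO[Si](c1ccccc1)(c1ccccc1)C(C)(C)C | starting material
4 | {[3-(4-benzyloxy-3,5-dimethoxyphenyl)prop-2-yn-1-yl]oxy}(tert-butyl)diphenylsilane | COc1cc(C#CCO[Si](c2ccccc2)(c2ccccc2)C(C)(C)C)cc(OC)c1OCc1ccccc1 | intermediate
5 | (Z)-{[3-(4-benzyloxy-3,5-dimethoxyphenyl)prop-2-en-1-yl]oxy}(tert-butyl)diphenylsilane | COc1cc(/C=C\CO[Si](c2ccccc2)(c2ccccc2)C(C)(C)C)cc(OC)c1OCc1ccccc1 | intermediate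
6 | dimethyl 2-(phenyl-λ3-iodanylidene)malonate (iodonium ylide of dimethyl malonate) | COC(=O)[C-](C(=O)OC)[I+]c1ccccc1 | starting material
7 | dimethyl (2R,3R)-2-(4-benzyloxy-3,5-dimethoxyphenyl)-3-[(tert-butyldiphenylsilyloxy)methyl]cyclopropane-1,1-dicarboxylate (cis) | COC(=O)C1(C(=O)OC)[C@@H](c2cc(OC)c(OCc3ccccc3)c(OC)c2)[C@H]1CO[Si](c1ccccc1)(c1ccccc1)C(C)(C)C | intermediate
8 | formaldehyde (used as paraformaldehyde) | C=O | starting material
9 | dimethyl (4R,5S)-5-(4-benzyloxy-3,5-dimethoxyphenyl)-4-[(tert-butyldiphenylsilyloxy)methyl]oxolane-3,3-dicarboxylate | COc1cc([C@H]2OCC(C(=O)OC)(C(=O)OC)[C@@H]2CO[Si](c2ccccc2)(c2ccccc2)C(C)(C)C)cc(OC)c1OCc1ccccc1 | intermediate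
10 | dimethyl (4R,5S)-5-(4-benzyloxy-3,5-dimethoxyphenyl)-4-(hydroxymethyl)oxolane-3,3-dicarboxylate | COc1cc([C@H]2OCC(C(=O)OC)(C(=O)OC)[C@@H]2CO)cc(OC)c1OCc1ccccc1 | intermediate
11 | methyl (3aR,4S,6aR)-4-(4-benzyloxy-3,5-dimethoxyphenyl)-1-oxotetrahydro-1H,3H-furo[3,4-c]furan-6a-carboxylate | COc1cc([C@H]2OC[C@]3(C(=O)OC)C(=O)OC[C@H]23)cc(OC)c1OCc1ccccc1 | intermediate
12 | (3aR,4S,6aR)-4-(4-benzyloxy-3,5-dimethoxyphenyl)tetrahydro-1H,3H-furo[3,4-c]furan-1-one | COc1cc([C@H]2OC[C@@H]3C(=O)OC[C@H]23)cc(OC)c1OCc1ccccc1 | intermediate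
13 | potassium enolate of 12 | COc1cc([C@H]2OCC3=C([O-])OC[C@H]23)cc(OC)c1OCc1ccccc1.[K+] | intermediate
14 | (3aR,4S,6aS)-4-(4-benzyloxy-3,5-dimethoxyphenyl)-6a-hydroxytetrahydro-1H,3H-furo[3,4-c]furan-1-one | COc1cc([C@H]2OC[C@]3(O)C(=O)OC[C@H]23)cc(OC)c1OCc1ccccc1 | intermediate
15 | (4-benzyloxy-3,5-dimethoxyphenyl)lithium | COc1cc([Li])cc(OC)c1OCc1ccccc1 | intermediate
16 | (3aR,4S,6aS)-1,4-bis(4-benzyloxy-3,5-dimethoxyphenyl)tetrahydro-1H,3H-furo[3,4-c]furan-1,6a-diol (lactol, C1 anomers) | COc1cc([C@H]2OC[C@]3(O)C(O)(c4cc(OC)c(OCc5ccccc5)c(OC)c4)OC[C@H]23)cc(OC)c1OCc1ccccc1 | intermediate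
17 | (3S,4R,5S)-5-(4-benzyloxy-3,5-dimethoxyphenyl)-3-[(4-benzyloxy-3,5-dimethoxyphenyl)(hydroxy)methyl]-4-(hydroxymethyl)oxolan-3-ol (both carbinol epimers) | COc1cc([C@H]2OC[C@](O)(C(O)c3cc(OC)c(OCc4ccccc4)c(OC)c3)[C@@H]2CO)cc(OC)c1OCc1ccccc1 | intermediate
18 | (3R,3aS,6S,6aR)-3,6-bis(4-benzyloxy-3,5-dimethoxyphenyl)tetrahydro-1H,3H-furo[3,4-c]furan-3a-ol | COc1cc([C@H]2OC[C@]3(O)[C@@H](c4cc(OC)c(OCc5ccccc5)c(OC)c4)OC[C@H]23)cc(OC)c1OCc1ccccc1 | intermediate
19 | (7R,8S,7'S,8'R)-8-hydroxysyringaresinol | COc1cc([C@H]2OC[C@]3(O)[C@@H](c4cc(OC)c(O)c(OC)c4)OC[C@H]23)cc(OC)c1O | target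

Total step count: 11. Longest linear sequence: 11 steps (1 → 2 → 4 → 5 → 7 → 9 → 11 → 12 → 14 → 16 → 18 → 19; compound 2 is used a second time in step 9).

**Steps most likely to fail**

Step 5. Three processes could undermine it:
- stereospecificity at C7' may be eroded if the strained cis-cyclopropane opens and recloses to its trans isomer before capture;
- Lewis acid-activated formaldehyde may hydroxymethylate the electron-rich arene;
- two formaldehyde units may be taken up to give a seven-membered acetal.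

The fallback sets out from 7 and comes back at 9, building the same two bonds stepwise by polar chemistry. Lewis acid-catalysed ring opening of 7 with methanol (Sc(OTf)3, MeOH, CH2Cl2) should give the benzylic methyl ether dimethyl 2-[(1S,2R)-1-(4-benzyloxy-3,5-dimethoxyphenyl)-1-methoxy-3-(tert-butyldiphenylsilyloxy)propan-2-yl]malonate F1. Hydroxymethylation of its malonate C–H with aqueous formaldehyde and K2CO3 in THF should give the hydroxymethyl malonate F2. BF3·OEt2 in CH2Cl2 at low temperature would then ionise the benzylic ether, and the primary hydroxyl would capture the cation (5-exo-trig) to give 9. The 4,5-trans isomer is favoured kinetically and thermodynamically, so the configuration of the methoxy-bearing carbon of F1 is immaterial.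

Step 4. Carbene transfer to the hindered (Z)-alkene may be slow, so that carbene dimerisation takes over, or the catalyst may discriminate the alkene faces poorly. The fallback sets out from 5 and comes back at 11; it tethers the carbene and replaces asymmetric catalysis by resolution.
- Desilylation of 5 (TBAF, THF) gives the (Z)-allylic alcohol F3.
- Acylation with methyl malonyl chloride and pyridine gives the mixed malonate F4.
- Diazo transfer with 4-acetamidobenzenesulfonyl azide and Et3N gives the diazomalonate F5.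
- Stereospecific intramolecular cyclopropanation with Rh2(esp)2 gives the racemic endo-aryl bicyclic lactone, whose enantiomers are separated by preparative chromatography on a chiral stationary phase; the enantiomer kept is methyl (1S,5R,6R)-6-(4-benzyloxy-3,5-dimethoxyphenyl)-2-oxo-3-oxabicyclo[3.1.0]hexane-1-carboxylate F6.
- F6 already contains ring B and, with 8 under the conditions of step 5, should give 11 directly.

Step 10. Capture of the benzylic cation may lack facial selectivity, the β-hydroxy cation may undergo a semipinacol shift, or the acid may ionise the ring A benzylic ether and epimerise C7'. The fallback sets out from 14 and comes back at 19; it closes ring B through a quinone methide under conditions that leave the O-benzylated ring A inert.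
- Silylation of 1 (TBSCl, imidazole, DMF) gives (4-bromo-2,6-dimethoxyphenoxy)(tert-butyl)dimethylsilane F7.
- Bromine–lithium exchange (n-BuLi, THF, −78 °C) gives the aryllithium F8, which adds to 14 to give the lactol F9.
- NaBH4 reduces F9 to the silylated triol F10.
- TBAF gives the free syringyl carbinol F11, which with pyridinium p-toluenesulfonate forms a p-quinone methide; the C9' hydroxyl adds to it in a 1,6-sense (5-exo-trig) with the aryl group exo, giving 4'-O-benzyl-8-hydroxysyringaresinol F12.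
- Hydrogenolysis (H2, Pd/C) then gives 19.

**Further compounds**
F1 | step 5 | dimethyl 2-[(1S,2R)-1-(4-benzyloxy-3,5-dimethoxyphenyl)-1-methoxy-3-(tert-butyldiphenylsilyloxy)propan-2-yl]malonate | COc1cc([C@@H](OC)[C@@H](CO[Si](c2ccccc2)(c2ccccc2)C(C)(C)C)C(C(=O)OC)C(=O)OC)cc(OC)c1OCc1ccccc1
F2 | step 5 | dimethyl 2-[(1S,2R)-1-(4-benzyloxy-3,5-dimethoxyphenyl)-1-methoxy-3-(tert-butyldiphenylsilyloxy)propan-2-yl]-2-(hydroxymethyl)malonate | COc1cc([C@@H](OC)[C@@H](CO[Si](c2ccccc2)(c2ccccc2)C(C)(C)C)C(CO)(C(=O)OC)C(=O)OC)cc(OC)c1OCc1ccccc1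
F3 | step 4 | (Z)-3-(4-benzyloxy-3,5-dimethoxyphenyl)prop-2-en-1-ol | COc1cc(/C=C\CO)cc(OC)c1OCc1ccccc1
F4 | step 4 | (Z)-3-(4-benzyloxy-3,5-dimethoxyphenyl)prop-2-en-1-yl methyl malonate | COC(=O)CC(=O)OC/C=C\c1cc(OC)c(OCc2ccccc2)c(OC)c1
F5 | step 4 | (Z)-3-(4-benzyloxy-3,5-dimethoxyphenyl)prop-2-en-1-yl methyl 2-diazomalonate | COC(=O)C(=[N+]=[N-])C(=O)OC/C=C\c1cc(OC)c(OCc2ccccc2)c(OC)c1
F6 | step 4 | methyl (1S,5R,6R)-6-(4-benzyloxy-3,5-dimethoxyphenyl)-2-oxo-3-oxabicyclo[3.1.0]hexane-1-carboxylate (aryl endo) | COC(=O)[C@]12[C@@H](c3cc(OC)c(OCc4ccccc4)c(OC)c3)[C@H]1COC2=O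
F7 | step 10 | (4-bromo-2,6-dimethoxyphenoxy)(tert-butyl)dimethylsilane | COc1cc(Br)cc(OC)c1O[Si](C)(C)C(C)(C)C
F8 | step 10 | [4-(tert-butyldimethylsilyloxy)-3,5-dimethoxyphenyl]lithium | COc1cc([Li])cc(OC)c1O[Si](C)(C)C(C)(C)C
F9 | step 10 | (3aR,4S,6aS)-4-(4-benzyloxy-3,5-dimethoxyphenyl)-1-[4-(tert-butyldimethylsilyloxy)-3,5-dimethoxyphenyl]tetrahydro-1H,3H-furo[3,4-c]furan-1,6a-diol (lactol, C1 anomers) | COc1cc([C@H]2OC[C@]3(O)C(O)(c4cc(OC)c(O[Si](C)(C)C(C)(C)C)c(OC)c4)OC[C@H]23)cc(OC)c1OCc1ccccc1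
F10 | step 10 | (3S,4R,5S)-5-(4-benzyloxy-3,5-dimethoxyphenyl)-3-{[4-(tert-butyldimethylsilyloxy)-3,5-dimethoxyphenyl](hydroxy)methyl}-4-(hydroxymethyl)oxolan-3-ol | COc1cc([C@H]2OC[C@](O)(C(O)c3cc(OC)c(O[Si](C)(C)C(C)(C)C)c(OC)c3)[C@@H]2CO)cc(OC)c1OCc1ccccc1
F11 | step 10 | (3S,4R,5S)-5-(4-benzyloxy-3,5-dimethoxyphenyl)-3-[hydroxy(4-hydroxy-3,5-dimethoxyphenyl)methyl]-4-(hydroxymethyl)oxolan-3-ol | COc1cc([C@H]2OC[C@](O)(C(O)c3cc(OC)c(O)c(OC)c3)[C@@H]2CO)cc(OC)c1OCc1ccccc1
F12 | step 10 | (3R,3aS,6S,6aR)-6-(4-benzyloxy-3,5-dimethoxyphenyl)-3-(4-hydroxy-3,5-dimethoxyphenyl)tetrahydro-1H,3H-furo[3,4-c]furan-3a-ol | COc1cc([C@H]2OC[C@]3(O)[C@@H](c4cc(OC)c(O)c(OC)c4)OC[C@H]23)cc(OC)c1OCc1ccccc1
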